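## Structural features

The target is a cembranoid: a fourteen-membered carbocycle (C1–C14) cis-fused across C1–C2 to an α-methylene-γ-butyrolactone (C15, C16, C17 and the oxygen on C2). The carbocycle carries an E,E skipped diene (C3=C4(Me) and C6=C7) around the doubly allylic C5, a tertiary allylic carbinol at C8, a trisubstituted epoxide at C11–C12(Me) and a secondary acetate at C13. The six stereocentres form three groups: the contiguous triad C11–C12–C13 (11S,12R,13S, acetoxy anti to the epoxide oxygen), the adjacent pair C1/C2 (1S,2S, syn, hence the cis lactone), and the isolated quaternary C8 (R). The pair C1/C2 is 1,3-related to C13 across the C14 methylene, so neither group can easily control the other. Fragile sites are the exocyclic enoate (a Michael acceptor whose C2–O bond is an allylic ester that zerovalent palladium can ionise), the epoxide (opened 5-exo by a free C8 hydroxyl, and prone to Payne migration beside a free C13 alkoxide), the acetate and the skipped diene. The real difficulty is to close the fourteen-membered ring in the presence of these groups without touching a stereocentre, and to relate the C1/C2 pair to the C11–C13 triad. The key step exploits C5: it lies between two E-alkenes and bears no stereocentre, so C5–C6 can be made from an allylic electrophile (C3=C4–C5) and an alkenyl metal at C6, and C6=C7–C8 is the vinyl carbinol unit of a terpene alcohol available as one enantiomer.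

## Logic of the disconnections

28 ⇒ 26 (through 27). The lactone C16–O bond and the two O–Si bonds are cut. As a lactone the C2 oxygen would be an allylic ester beside C3=C4 during the palladium step, so it is kept as a silyl ether until the ring is closed. This turns the bicycle into a monocycle. The forward step must free two hydroxyls under conditions that are neither acidic nor strongly basic, and the C2 hydroxyl must then close on the methyl ester unaided; C13 is already the acetate, so no six-membered lactone can compete.

26 ⇒ 25. The C5–C6 bond is cut. It is the only ring bond flanked by two alkenes and by no stereocentre, and it maps onto an allylic chloride and an E-alkenylboronate. The macrocycle becomes an open chain. Both 25 and 26 keep the skeleton and the configurations 1S,2S,8R,11S,12R,13S of 28. A seco compound with a free C8 hydroxyl beside the epoxide, or with the chloride made late, would be weaker, so 25 carries silyl ethers at both C2 and C8 and its chloride comes from 22. The forward step demands high dilution, bond formation at C5 and not C3, and retention of both E geometries.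

25 ⇒ 24 ⇒ 17 + 22. The C2 O–Si bond and then the C1–C2 bond are cut. This bond joins the only two adjacent stereocentres not yet present and divides the chain into a large chiral allyl donor and a small achiral enal. The forward step must give the syn pair, which a closed chair transition state with the C14 chain cis to CH2B provides. It must also choose the enal face; since C13 is 1,3 to C1 and cannot do this reliably, a chiral acid catalyst is asked to. The product 24 must not lactonise before it is silylated.

17 ⇒ 16 ⇒ 15 ⇒ 14 ⇒ 12 + 13. The C17–B bond, the two acetyl C–O bonds, the C13 O–Si bond and the C1–C15 bond are cut. The acrylate carbons C15–C17 come from 13, and the transient C1 carbinol of 14–16 is the handle for the allylic transposition that places boron on C17. The gain is the simple aldehyde 12. The forward sequence needs a poor leaving group on C13 while the amine catalyst is present (hence a silyl ether, exchanged for the acetate afterwards), and an SN2′ borylation that gives one alkene geometry from both C1 epimers.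

12 ⇒ 11 ⇒ 7 + 8 (through 9 and 10). The C13–C14 bond is cut. C13 sits beside the epoxide, so addition to an α,β-epoxy aldehyde can set it, and the two-carbon donor 8 carries C14 and C1 at a level that one reduction turns into the aldehyde. The forward step needs anti addition relative to the epoxide oxygen and immediate protection of the aldolate.

7 ⇒ 6 ⇒ 4 + 5. The C13 oxidation level is adjusted and the C6=C7 alkene is cut by a metathesis transform. This installs the E-alkenylboron early, when the molecule has a single alkene. The forward metathesis must come after the epoxidation, otherwise the diene would ring-close.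

4 ⇒ 3 ⇒ 2 ⇒ 1. The two epoxide C–O bonds, the C13–O bond and the C8 O–Si bond are cut. 1 supplies C6–C13, both methyl groups and the C8 stereocentre. The forward steps need E-selective oxidation of one methyl group, reagent-controlled epoxidation, and silylation of C8–OH before the epoxide exists.

22 ⇒ 21 ⇒ 20 ⇒ 19 ⇒ 18. The C2 oxidation level, the acetate, the C5–Cl bond and the C5–O bond are cut. The chloride is placed before fragment union, so no late activation is needed on the full chain. The forward steps must keep the E geometry and leave the allylic chloride untouched.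

## Other disconnections considered

Alternative 1: The cut runs across C15–C1 and C13–C14 (both formed) with loss of C15–C13. The lactone A1, cis-fused to the fourteen-membered 11-en-13-one, would come from the fifteen-membered β-keto lactone A2 by irradiation: the enol C15=C13 adds to the vinyl group on C2 and the cyclobutanol opens by retro-aldol cleavage.
- In favour: A2 is closed by macrolactonisation, and one operation then forms two C–C bonds and both rings.
- Better than the chosen plan on one point: the short O–C16–C15 tether should deliver C15 to C1 on the face set by C2, so the cis fusion would come from C2 alone, whereas step 16 needs an external chiral catalyst.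
- Against it here: straight versus crossed addition across so large a ring cannot be secured by design, and the C11=C12–C13 enone and the skipped diene are competing chromophores that can isomerise.
- A1 still lacks the methylene, the epoxide, the C13 centre and the acetate. These would be added on the macrocycle by methylenation, reduction and epoxidation, with control resting on ring conformation and not on reagents as in steps 3 and 6.
- Comparison: the chosen closure is a thermal, catalytic two-electron reaction at a bond without stereocentres. Step counts are similar up to ring closure, but Alternative 1 would need about five operations after A1 against one after 26.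

Alternative 2: The cut is C9–C10. The macrocyclic sulfone A3 would form when the seco compound A4, deprotonated at the C13 hydroxyl and at C10, attacks the CH2 of its C8–C9 epoxide and releases the C8 alkoxide.
- In favour: sulfone carbanion alkylation is an established way to close cembrane rings and needs no transition metal.
- Equal to the chosen plan on one point: the ring closes at a carbon whose configuration does not matter, since the C10 and acetal epimers converge later.
- Against it here: two equivalents of strong base exclude the acrylate, the acetate and the C11–C12 epoxide, so A3 carries a lactol acetal and a C11=C12 alkene.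
- After ring closure it would need reductive desulfonylation of an allylic sulfone (risk of alkene migration) and hydroxyl-directed epoxidation of C11=C12, in which the C8 carbinol would compete by directing to C6=C7. Acetal oxidation, methylenation and acetylation would follow.
- Comparison: C8 would have to be made as an enantiopure 2,2-disubstituted epoxide, whereas here it is bought with 1. Alternative 2 is better in cost and in avoiding boron–palladium compatibility questions, and worse in functional-group tolerance and in steps after the ring is made (six or more).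

Alternative 3: The cut is C14–C1. On heating, the sixteen-membered allyl vinyl ether A6 would undergo a [3,3] shift that forms C14–C1, breaks O–C17 and gives the fourteen-membered ketone A5.
- In favour: the large oxacycle is reached by lactonisation and carbonyl methylenation, and the shift is reagent-free.
- Equal or better on two points: the macrolactonisation is at least as dependable a ring closure as step 18, and C1 would be set in an ordered cyclic transition state next to C2 without an external catalyst, if the geometry cooperates.
- Against it here: the chair or boat preference inside a macrocycle and the C15=C1 geometry together decide C1 and cannot be predicted with confidence, and the enol ether is acid-labile.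
- A5 is far from 28: C16 must be oxidised to the acid, the C2 ether removed, the lactone closed, C13 reduced, C11=C12 epoxidised selectively, and the product acetylated and desilylated.
- Comparison: the chosen plan fixes C11–C13 early under reagent or substrate control and ends one step after ring closure. Alternative 3 postpones this to the macrocycle and would need about seven further steps.

Key step: step 18

Remark on the chemistry: atom labels C1–C17 are those of the macrocycle (C15 on C1, C16 the carbonyl, C17 the methylene); Bpin is the 4,4,5,5-tetramethyl-1,3,2-dioxaborolan-2-yl group; pinacol boronates and triethylsilyl ethers are assumed to survive chromatography on buffered silica.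

## Route

Step 1
Reactants: 1 (R)-linalool
Product: 2 (R)-linalool triethylsilyl ether
Conditions: Et3SiOTf, 2,6-lutidine, CH2Cl2, −78 → 0 °C
Reagents that add atoms: triethylsilyl trifluoromethanesulfonate, CC[Si](CC)(CC)OS(=O)(=O)C(F)(F)F
Why: Silylation of the tertiary carbinol with a silyl triflate and a hindered base is standard; it masks the C8 oxygen so that it cannot later open the C11–C12 epoxide in a 5-exo mode, and the R centre is not touched.

Step 2
Reactants: 2 (R)-linalool triethylsilyl ether
Product: 3 (2E,6R)-2,6-dimethyl-6-(triethylsilyloxy)octa-2,7-dien-1-ol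
Conditions: SeO2 (0.3 equiv), t-BuOOH, salicylic acid (cat.), CH2Cl2, rt
Reagents that add atoms: tert-butyl hydroperoxide, CC(C)(C)OO
Why: Riley allylic oxidation (ene reaction, then [2,3] shift) attacks the trisubstituted alkene at its E methyl group and should give the E allylic alcohol; the vinyl group has no allylic hydrogen.

Step 3
Reactants: 3 (2E,6R)-2,6-dimethyl-6-(triethylsilyloxy)octa-2,7-dien-1-ol
Product: 4 (2S,3S)-epoxy alcohol with the C6=C7 vinyl group
Conditions: Ti(OiPr)4 (10 mol%), L-(+)-diethyl tartrate (12 mol%), t-BuOOH, 4 Å molecular sieves, CH2Cl2, −20 °C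
Reagents that add atoms: tert-butyl hydroperoxide, CC(C)(C)OO
Why: Sharpless asymmetric epoxidation of the primary E allylic alcohol; with the L-(+)-tartrate the oxygen is delivered to the face that gives the (2S,3S)-epoxy alcohol, which sets C11 (S) and C12 of the target under reagent control, and the isolated vinyl group is not epoxidised.

Step 4
Reactants: 4 (2S,3S)-epoxy alcohol with the C6=C7 vinyl group; 5 vinylboronic acid pinacol ester
Product: 6 (E)-alkenylboronate epoxy alcohol
Conditions: second-generation Grubbs catalyst (5 mol%), CH2Cl2, 40 °C
Reagents that add atoms: none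
Why: Olefin cross-metathesis of the monosubstituted alkene with the vinylboronate should give the E alkenylboronate, the bulky C8 and boryl groups ending trans; 4 has no second alkene, so the ring-closing metathesis that would destroy a diene such as 3 cannot occur.

Step 5
Reactants: 6 (E)-alkenylboronate epoxy alcohol
Product: 7 (2R,3S)-epoxy aldehyde
Conditions: PhI(OAc)2, TEMPO (10 mol%), CH2Cl2, rt
Reagents that add atoms: none
Why: Nitroxyl-catalysed oxidation of a primary alcohol stops at the aldehyde under nearly neutral conditions; C12 is quaternary, so the epoxy aldehyde cannot epimerise, and the boronate, epoxide and silyl ether are inert.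

Step 6
Reactants: 7 (2R,3S)-epoxy aldehyde; 8 N-methoxy-N-methylacetamide
Product: 11 (13S)-trimethylsilyloxy N-methoxy-N-methylamide, via lithium enolate 9 (not isolated), via lithium aldolate 10 (not isolated)
Conditions: LiN(iPr)2, THF, −78 °C; then 7; then Me3SiCl, −78 → −20 °C
Reagents that add atoms: chlorotrimethylsilane, C[Si](C)(C)Cl
Why: Aldol addition of an amide enolate to an α,β-epoxy aldehyde; in the non-chelated Felkin–Anh/Cornforth arrangement the nucleophile approaches anti to the epoxide C–O bond, which should give the 13S (anti) aldolate; trapping it in the flask as the silyl ether means no β-hydroxy aldehyde appears later.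

Step 7
Reactants: 11 (13S)-trimethylsilyloxy N-methoxy-N-methylamide
Product: 12 (13S)-trimethylsilyloxy aldehyde (C1 as CHO)
Conditions: iBu2AlH, THF, −78 °C; aq. potassium sodium tartrate
Reagents that add atoms: none
Why: An N-methoxy-N-methylamide is reduced by iBu2AlH to a chelated hemiaminal that releases the aldehyde only on work-up, so over-reduction is avoided; at −78 °C the epoxide, boronate and silyl ethers should persist.

Step 8
Reactants: 12 (13S)-trimethylsilyloxy aldehyde (C1 as CHO); 13 methyl acrylate
Product: 14 Baylis–Hillman adduct (C1 carbinol, both epimers)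
Conditions: DABCO (1 equiv), neat in 13, rt
Reagents that add atoms: none
Why: The Baylis–Hillman reaction joins the acrylate α-carbon (C15) to C1; the new C1 carbinol centre is left uncontrolled because step 11 erases it, and the β-oxygen is a silyl ether, a poor leaving group towards E1cB loss under the amine.

Step 9
Reactants: 14 Baylis–Hillman adduct (C1 carbinol, both epimers)
Product: 15 C1,C13-diol
Conditions: PPTS (10 mol%), MeOH, 0 °C
Reagents that add atoms: none
Why: Acid-catalysed methanolysis cleaves the secondary trimethylsilyl ether far faster than the tertiary triethylsilyl ether at C8, so only the C13 hydroxyl is set free.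

Step 10
Reactants: 15 C1,C13-diol
Product: 16 C1,C13-diacetate
Conditions: Ac2O, DMAP (cat.), pyridine, 0 °C → rt
Reagents that add atoms: acetic anhydride, CC(=O)OC(C)=O
Why: Acetylation of both secondary hydroxyls installs at once the C13 acetate of the target and the allylic acetate leaving group at C1.

Step 11
Reactants: 16 C1,C13-diacetate
Product: 17 (E)-2-(methoxycarbonyl)allyl pinacol boronate (boron on C17)
Conditions: B2pin2, CuCl (10 mol%), KOAc, DMF, rt
Reagents that add atoms: bis(pinacolato)diboron, CC1(C)OB(OC1(C)C)B1OC(C)(C)C(C)(C)O1
Why: Copper-catalysed borylation of a Baylis–Hillman acetate (conjugate addition of a boryl–copper species, then β-elimination of acetate, overall SN2′); both C1 epimers converge on one trisubstituted alkene with the C14 chain trans to the ester and cis to CH2B, the geometry favoured by allylic strain.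

Step 12
Reactants: 18 prenyl acetate
Product: 19 (2E)-4-hydroxy-3-methylbut-2-en-1-yl acetate
Conditions: SeO2 (0.3 equiv), t-BuOOH, salicylic acid (cat.), CH2Cl2, rt
Reagents that add atoms: tert-butyl hydroperoxide, CC(C)(C)OO
Why: Riley oxidation of the trisubstituted alkene at its E methyl group should give the E allylic alcohol that becomes C5.

Step 13
Reactants: 19 (2E)-4-hydroxy-3-methylbut-2-en-1-yl acetate
Product: 20 (2E)-4-chloro-3-methylbut-2-en-1-yl acetate
Conditions: PPh3, CCl4, CH2Cl2, 0 °C → rt
Reagents that add atoms: tetrachloromethane, ClC(Cl)(Cl)Cl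
Why: The Appel reaction converts the primary allylic alcohol into the chloride by SN2 displacement at CH2, without allylic transposition and without touching the acetate.

Step 14
Reactants: 20 (2E)-4-chloro-3-methylbut-2-en-1-yl acetate
Product: 21 (2E)-4-chloro-3-methylbut-2-en-1-ol
Conditions: K2CO3 (cat.), MeOH, 0 °C
Reagents that add atoms: none
Why: Base-catalysed transesterification removes the acetate; at 0 °C displacement of the allylic chloride by methoxide should not compete.

Step 15
Reactants: 21 (2E)-4-chloro-3-methylbut-2-en-1-ol
Product: 22 (2E)-4-chloro-3-methylbut-2-enal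
Conditions: MnO2, CH2Cl2, rt
Reagents that add atoms: none
Why: MnO2 oxidises allylic alcohols selectively to enals under neutral heterogeneous conditions, which keeps the E geometry and the allylic chloride.

Step 16
Reactants: 17 (E)-2-(methoxycarbonyl)allyl pinacol boronate (boron on C17); 22 (2E)-4-chloro-3-methylbut-2-enal
Product: 24 (1S,2S)-hydroxy ester (seco chloride boronate with free C2 hydroxyl), via pinacol borate 23 (not isolated)
Conditions: (R)-TRIP [(R)-3,3′-bis(2,4,6-triisopropylphenyl)-1,1′-binaphthyl-2,2′-diyl hydrogen phosphate] (10 mol%), 4 Å molecular sieves, toluene, 0 °C → rt; aq. NaHCO3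
Reagents that add atoms: none
Why: Proposed new method: the chiral phosphoric acid is expected to hydrogen-bond to a boronate oxygen of 17 and to the formyl hydrogen of 22 in the closed chair transition state, which should accelerate the ester-deactivated allylboronate and direct it to the Re face of the enal (2S), while the C14 chain cis to CH2B sits axial and the alkenyl group equatorial, giving the syn pair (1S); the closest known reaction types are the chiral phosphoric acid-catalysed allyl- and crotylboration of aldehydes with pinacol boronates and the thermal or Brønsted acid-promoted addition of 2-(alkoxycarbonyl)allyl pinacol boronates to aldehydes.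

Step 17
Reactants: 24 (1S,2S)-hydroxy ester (seco chloride boronate with free C2 hydroxyl)
Product: 25 seco chloride boronate (C2 and C8 triethylsilyl ethers, acrylate methyl ester, epoxide, acetate)
Conditions: Et3SiOTf, 2,6-lutidine, CH2Cl2, −78 °C
Reagents that add atoms: triethylsilyl trifluoromethanesulfonate, CC[Si](CC)(CC)OS(=O)(=O)C(F)(F)F
Why: Silylation with the triflate and a non-nucleophilic base at low temperature is faster than lactonisation and does not displace the allylic chloride; the silyl ether keeps C2–O from becoming an allylic ester that palladium could ionise.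

Step 18
Reactants: 25 seco chloride boronate (C2 and C8 triethylsilyl ethers, acrylate methyl ester, epoxide, acetate)
Product: 26 macrocyclic bis(triethylsilyl) ether methyl ester
Conditions: Pd(PPh3)4 (10 mol%), CsF (3 equiv), THF, 50 °C, slow addition of 25 to a final concentration of about 1 mM
Reagents that add atoms: none
Why: Zerovalent palladium ionises the primary allylic chloride to an η3-allyl complex spanning C3–C5, fluoride turns the pinacol boronate into a fluoroborate that passes the E-alkenyl group to palladium, and reductive elimination joins C6 to the unsubstituted terminus C5. The closest known reaction type is the palladium-catalysed Suzuki–Miyaura (or Stille) coupling of allylic halides with alkenyl metals, which has been used to close macrocyclic 1,4-dienes. The fourteen-membered carbocycle is closed by this C(sp3)–C(sp2) reductive elimination at high dilution; bonding at C3 would give a twelve-membered ring at a carbon crowded by the silyloxy-bearing C2 and is disfavoured on both counts. No stereocentre is formed, and C1, C2, C8 and C11–C13 are spectators because the new bond lies between two alkenes. The step needs C5 over C3 selectivity, retention of both E geometries and inertness of the other electrophilic sites. These are secured because the alkenylboronate transmetalates with retention, syn/anti exchange of the allyl complex would require palladium on the hindered C3, the C2 oxygen is a silyl ether, the C13 acetate and the epoxide are not allylic, and the acrylate has no leaving group. Fluoride activation keeps the medium nearly neutral, so acetate, acrylate and silyl ethers should persist.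

Step 19
Reactants: 26 macrocyclic bis(triethylsilyl) ether methyl ester
Product: 28 CNP0288879.3, via dihydroxy ester 27 (not isolated)
Conditions: Bu4NF, AcOH (1:1), THF, 0 °C → rt
Reagents that add atoms: none
Why: Buffered fluoride cleaves both triethylsilyl ethers without acid or strong base; the freed C2 hydroxyl is syn to the acrylate ester and should close the γ-lactone with loss of methanol, while C13 is blocked as the acetate so that no six-membered lactone can form.

## Compound list

1 | (R)-linalool, (3R)-3,7-dimethylocta-1,6-dien-3-ol | C=C[C@](C)(O)CCC=C(C)C | starting material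
2 | triethyl{[(3R)-3,7-dimethylocta-1,6-dien-3-yl]oxy}silane | C=C[C@](C)(O[Si](CC)(CC)CC)CCC=C(C)C | intermediate
3 | (2E,6R)-2,6-dimethyl-6-(triethylsilyloxy)octa-2,7-dien-1-ol | C=C[C@](C)(O[Si](CC)(CC)CC)CC/C=C(\C)CO | intermediate
4 | {(2S,3S)-2-methyl-3-[(3R)-3-methyl-3-(triethylsilyloxy)pent-4-en-1-yl]oxiran-2-yl}methanol | C=C[C@](C)(O[Si](CC)(CC)CC)CC[C@@H]1O[C@@]1(C)CO | intermediate
5 | vinylboronic acid pinacol ester, 2-ethenyl-4,4,5,5-tetramethyl-1,3,2-dioxaborolane | C=CB1OC(C)(C)C(C)(C)O1 | starting material
6 | {(2S,3S)-2-methyl-3-[(3R,4E)-3-methyl-5-Bpin-3-(triethylsilyloxy)pent-4-en-1-yl]oxiran-2-yl}methanol | CC1(C)OB(OC1(C)C)/C=C/[C@](C)(O[Si](CC)(CC)CC)CC[C@@H]2O[C@@]2(C)CO | intermediate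
7 | (2R,3S)-2-methyl-3-[(3R,4E)-3-methyl-5-Bpin-3-(triethylsilyloxy)pent-4-en-1-yl]oxirane-2-carbaldehyde | CC1(C)OB(OC1(C)C)/C=C/[C@](C)(O[Si](CC)(CC)CC)CC[C@@H]2O[C@@]2(C)C=O | intermediate
8 | N-methoxy-N-methylacetamide | CC(=O)N(C)OC | starting material
9 | lithium 1-[methoxy(methyl)amino]ethenolate (lithium enolate of 8) | C=C(O[Li])N(C)OC | intermediate
10 | lithium (1S)-3-[methoxy(methyl)amino]-1-{(2S,3S)-2-methyl-3-[(3R,4E)-3-methyl-5-Bpin-3-(triethylsilyloxy)pent-4-en-1-yl]oxiran-2-yl}-3-oxopropan-1-olate | CC1(C)OB(OC1(C)C)/C=C/[C@](C)(O[Si](CC)(CC)CC)CC[C@@H]2O[C@@]2(C)[C@@H](O[Li])CC(=O)N(C)OC | intermediate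
11 | (3S)-N-methoxy-N-methyl-3-{(2R,3S)-2-methyl-3-[(3R,4E)-3-methyl-5-Bpin-3-(triethylsilyloxy)pent-4-en-1-yl]oxiran-2-yl}-3-(trimethylsilyloxy)propanamide | CC1(C)OB(OC1(C)C)/C=C/[C@](C)(O[Si](CC)(CC)CC)CC[C@@H]2O[C@@]2(C)[C@@H](O[Si](C)(C)C)CC(=O)N(C)OC | intermediate
12 | (3S)-3-{(2R,3S)-2-methyl-3-[(3R,4E)-3-methyl-5-Bpin-3-(triethylsilyloxy)pent-4-en-1-yl]oxiran-2-yl}-3-(trimethylsilyloxy)propanal | CC1(C)OB(OC1(C)C)/C=C/[C@](C)(O[Si](CC)(CC)CC)CC[C@@H]2O[C@@]2(C)[C@@H](O[Si](C)(C)C)CC=O | intermediate
13 | methyl acrylate | C=CC(=O)OC | starting material
14 | methyl (5S)-3-hydroxy-2-methylidene-5-{(2R,3S)-2-methyl-3-[(3R,4E)-3-methyl-5-Bpin-3-(triethylsilyloxy)pent-4-en-1-yl]oxiran-2-yl}-5-(trimethylsilyloxy)pentanoate, both C3 epimers | CC1(C)OB(OC1(C)C)/C=C/[C@](C)(O[Si](CC)(CC)CC)CC[C@@H]2O[C@@]2(C)[C@@H](O[Si](C)(C)C)CC(O)C(=C)C(=O)OC | intermediate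
15 | methyl (5S)-3,5-dihydroxy-2-methylidene-5-{(2S,3S)-2-methyl-3-[(3R,4E)-3-methyl-5-Bpin-3-(triethylsilyloxy)pent-4-en-1-yl]oxiran-2-yl}pentanoate, both C3 epimers | CC1(C)OB(OC1(C)C)/C=C/[C@](C)(O[Si](CC)(CC)CC)CC[C@@H]2O[C@@]2(C)[C@@H](O)CC(O)C(=C)C(=O)OC | intermediate
16 | methyl (5S)-3,5-bis(acetyloxy)-2-methylidene-5-{(2R,3S)-2-methyl-3-[(3R,4E)-3-methyl-5-Bpin-3-(triethylsilyloxy)pent-4-en-1-yl]oxiran-2-yl}pentanoate, both C3 epimers | CC1(C)OB(OC1(C)C)/C=C/[C@](C)(O[Si](CC)(CC)CC)CC[C@@H]2O[C@@]2(C)[C@@H](OC(C)=O)CC(OC(C)=O)C(=C)C(=O)OC | intermediate
17 | methyl (2E,5S)-5-(acetyloxy)-2-(Bpin-methyl)-5-{(2R,3S)-2-methyl-3-[(3R,4E)-3-methyl-5-Bpin-3-(triethylsilyloxy)pent-4-en-1-yl]oxiran-2-yl}pent-2-enoate | CC1(C)OB(OC1(C)C)/C=C/[C@](C)(O[Si](CC)(CC)CC)CC[C@@H]2O[C@@]2(C)[C@@H](OC(C)=O)C/C=C(\CB3OC(C)(C)C(C)(C)O3)C(=O)OC | intermediate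
18 | prenyl acetate, 3-methylbut-2-en-1-yl acetate | CC(C)=CCOC(C)=O | starting material
19 | (2E)-4-hydroxy-3-methylbut-2-en-1-yl acetate | OC/C(C)=C/COC(C)=O | intermediate
20 | (2E)-4-chloro-3-methylbut-2-en-1-yl acetate | ClC/C(C)=C/COC(C)=O | intermediate
21 | (2E)-4-chloro-3-methylbut-2-en-1-ol | ClC/C(C)=C/CO | intermediate
22 | (2E)-4-chloro-3-methylbut-2-enal | ClC/C(C)=C/C=O | intermediate
23 | pinacol borate of 24: methyl (3S,4S,5E)-3-[(2S)-2-(acetyloxy)-2-{(2R,3S)-2-methyl-3-[(3R,4E)-3-methyl-5-Bpin-3-(triethylsilyloxy)pent-4-en-1-yl]oxiran-2-yl}ethyl]-7-chloro-6-methyl-2-methylidene-4-(Bpin-oxy)hept-5-enoate | CC1(C)OB(OC1(C)C)/C=C/[C@](C)(O[Si](CC)(CC)CC)CC[C@@H]2O[C@@]2(C)[C@@H](OC(C)=O)C[C@@H](C(=C)C(=O)OC)[C@@H](OB3OC(C)(C)C(C)(C)O3)/C=C(\C)CCl | intermediate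
24 | methyl (3S,4S,5E)-3-[(2S)-2-(acetyloxy)-2-{(2R,3S)-2-methyl-3-[(3R,4E)-3-methyl-5-Bpin-3-(triethylsilyloxy)pent-4-en-1-yl]oxiran-2-yl}ethyl]-7-chloro-4-hydroxy-6-methyl-2-methylidenehept-5-enoate | CC1(C)OB(OC1(C)C)/C=C/[C@](C)(O[Si](CC)(CC)CC)CC[C@@H]2O[C@@]2(C)[C@@H](OC(C)=O)C[C@@H](C(=C)C(=O)OC)[C@@H](O)/C=C(\C)CCl | intermediate
25 | methyl (3S,4S,5E)-3-[(2S)-2-(acetyloxy)-2-{(2R,3S)-2-methyl-3-[(3R,4E)-3-methyl-5-Bpin-3-(triethylsilyloxy)pent-4-en-1-yl]oxiran-2-yl}ethyl]-7-chloro-6-methyl-2-methylidene-4-(triethylsilyloxy)hept-5-enoate | CC1(C)OB(OC1(C)C)/C=C/[C@](C)(O[Si](CC)(CC)CC)CC[C@@H]2O[C@@]2(C)[C@@H](OC(C)=O)C[C@@H](C(=C)C(=O)OC)[C@@H](O[Si](CC)(CC)CC)/C=C(\C)CCl | intermediate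
26 | methyl 2-[(1S,2S,3E,6E,8R,11S,12R,13S)-13-(acetyloxy)-11,12-epoxy-4,8,12-trimethyl-2,8-bis(triethylsilyloxy)cyclotetradeca-3,6-dien-1-yl]prop-2-enoate | C1/C=C/[C@](C)(O[Si](CC)(CC)CC)CC[C@@H]2O[C@@]2(C)[C@@H](OC(C)=O)C[C@@H](C(=C)C(=O)OC)[C@@H](O[Si](CC)(CC)CC)/C=C1\C | intermediate
27 | methyl 2-[(1S,2S,3E,6E,8R,11S,12R,13S)-13-(acetyloxy)-11,12-epoxy-2,8-dihydroxy-4,8,12-trimethylcyclotetradeca-3,6-dien-1-yl]prop-2-enoate | C1/C=C/[C@](C)(O)CC[C@@H]2O[C@@]2(C)[C@@H](OC(C)=O)C[C@@H](C(=C)C(=O)OC)[C@@H](O)/C=C1\C | intermediate
28 | CNP0288879.3, (1S,2S,3E,6E,8R,11S,12R,13S)-13-acetoxy-11,12-epoxy-8-hydroxycembra-3,6,15(17)-trien-16,2-olide (numbering as above) | C=C1C(=O)O[C@H]2/C=C(\C)C/C=C/[C@](C)(O)CC[C@@H]3O[C@@]3(C)[C@@H](OC(C)=O)C[C@@H]12 | target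

## Step count and least certain steps

Total: 19 steps. Longest linear sequence: 15 steps (steps 1–11 and 16–19); the enal 22 is made in four steps (12–15).

Step 16 (new method). The phosphoric acid may fail to accelerate the ester-deactivated allylboronate, so that the uncatalysed pathway erodes facial control. The acid may also open the trisubstituted epoxide or promote lactonisation onto C16, and the weak intrinsic bias of the C13 acetoxy side chain may oppose the catalyst. Fallback with known chemistry: from 17 and 22, the uncatalysed thermal allylboration (toluene, 60–80 °C), established for pinacol 2-(alkoxycarbonyl)allylboronates made from Baylis–Hillman acetates, through the same borate 23 to 24. This gives up catalyst control: the closed transition state secures only the syn relationship, and the (1S,2S) and (1R,2R) isomers would be separated by chromatography at 24. No new compound arises (F0).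

Step 18 (key step). Transmetalation of an alkenylboronate beside the quaternary, silyloxy-bearing C8 may be slow. Intermolecular coupling, protodeboronation, β-hydride elimination of the allyl complex to a diene, or syn/anti exchange that scrambles the C3=C4 geometry could then compete. Fallback: from 25, cleave the pinacol ester with NaIO4 and NH4OAc in aqueous acetone to the seco alkenylboronic acid F1. Cyclise F1 with Pd(PPh3)4 and TlOEt in aqueous THF at room temperature, where the free boronic acid transmetalates through a palladium alkoxide or hydroxide and should react faster; this returns to the route at 26.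

Step 4. Metathesis at a vinyl group on a fully substituted silyloxy carbon may be slow, so that homodimerisation of 5 and catalyst decay win. Fallback: from 4, cleave the vinyl group with OsO4 (cat.) and NaIO4 to the α-silyloxy aldehyde F2, which has no α-hydrogen. A chromium-mediated boryl olefination (CrCl2, Cl2CHBpin, LiI, THF; divalent chromium) then gives the E alkenylboronate and returns to the route at 6.

Step 6. Lithium may bridge the aldehyde and epoxide oxygens, which reverses the facial preference and erodes the anti selectivity; retro-aldol cleavage before silylation is a second risk. Fallback: from 7 and 8, quench the aldol with aqueous NH4Cl to the β-hydroxy amide F3 (both C13 epimers) and oxidise it (SO3·pyridine, DMSO, iPr2NEt) to the β-keto amide F4. Reduce F4 with Zn(BH4)2 in Et2O at −20 °C; here the zinc chelate between ketone and epoxide oxygens is put to use, and hydride attack away from the ring C–C bond is known to give the anti epoxy alcohol, the (13S)-hydroxy amide F5. Silylation (Me3SiCl, imidazole) returns to the route at 11.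

Step 8. Slow turnover under the amine may allow β-elimination of silanol from the β-silyloxy aldehyde or its self-condensation. Fallback: from 12, hydroalumination of methyl propiolate with iBu2AlH and N-methylmorpholine N-oxide in THF gives the α-aluminoacrylate F6, [1-(methoxycarbonyl)ethenyl]diisobutylaluminium. F6 adds to the aldehyde within hours without amine base and returns to the route at 14.

Step 19. Once both hydroxyls are free, transannular opening of the epoxide by the C8 hydroxyl, acetate migration or incomplete lactonisation may occur. Fallback: from 26, deprotect in two stages. HF·pyridine buffered with pyridine (THF, 0 °C) should cleave the less hindered secondary allylic silyl ether first and allow lactonisation while C8 is still masked, giving the C8 triethylsilyl ether of the target F7. F7 is then desilylated under anhydrous, non-acidic conditions with tris(dimethylamino)sulfonium difluorotrimethylsilicate in DMF at 0 °C, which returns to the route at 28.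

## Further compounds

F0 | step 16 | none | none
F1 | step 18 | seco alkenylboronic acid: [(1E,3R)-...]boronic acid analogue of 25 with B(OH)2 on C6 | OB(O)/C=C/[C@](C)(O[Si](CC)(CC)CC)CC[C@@H]1O[C@@]1(C)[C@@H](OC(C)=O)C[C@@H](C(=C)C(=O)OC)[C@@H](O[Si](CC)(CC)CC)/C=C(\C)CCl
F2 | step 4 | (2R)-4-[(2S,3S)-3-(hydroxymethyl)-3-methyloxiran-2-yl]-2-methyl-2-(triethylsilyloxy)butanal | O=C[C@](C)(O[Si](CC)(CC)CC)CC[C@@H]1O[C@@]1(C)CO
F3 | step 6 | 3-hydroxy-N-methoxy-N-methyl-3-{(2S,3S)-2-methyl-3-[(3R,4E)-3-methyl-5-Bpin-3-(triethylsilyloxy)pent-4-en-1-yl]oxiran-2-yl}propanamide, both C3 epimers | CC1(C)OB(OC1(C)C)/C=C/[C@](C)(O[Si](CC)(CC)CC)CC[C@@H]2O[C@@]2(C)C(O)CC(=O)N(C)OC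
F4 | step 6 | N-methoxy-N-methyl-3-{(2R,3S)-2-methyl-3-[(3R,4E)-3-methyl-5-Bpin-3-(triethylsilyloxy)pent-4-en-1-yl]oxiran-2-yl}-3-oxopropanamide | CC1(C)OB(OC1(C)C)/C=C/[C@](C)(O[Si](CC)(CC)CC)CC[C@@H]2O[C@@]2(C)C(=O)CC(=O)N(C)OC
F5 | step 6 | (3S)-3-hydroxy-N-methoxy-N-methyl-3-{(2S,3S)-2-methyl-3-[(3R,4E)-3-methyl-5-Bpin-3-(triethylsilyloxy)pent-4-en-1-yl]oxiran-2-yl}propanamide | CC1(C)OB(OC1(C)C)/C=C/[C@](C)(O[Si](CC)(CC)CC)CC[C@@H]2O[C@@]2(C)[C@@H](O)CC(=O)N(C)OC
F6 | step 8 | [1-(methoxycarbonyl)ethenyl]diisobutylaluminium | C=C(C(=O)OC)[Al](CC(C)C)CC(C)C
F7 | step 19 | C8 triethylsilyl ether of the target | C=C1C(=O)O[C@H]2/C=C(\C)C/C=C/[C@](C)(O[Si](CC)(CC)CC)CC[C@@H]3O[C@@]3(C)[C@@H](OC(C)=O)C[C@@H]12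
A1 | alternative 1 | cis-fused γ-lactone on the fourteen-membered 11-en-13-one, C8 triethylsilyl ether, no exocyclic methylene | C1C(=O)O[C@H]2/C=C(\C)C/C=C/[C@](C)(O[Si](CC)(CC)CC)CC/C=C(\C)C(=O)C[C@@H]12
A2 | alternative 1 | fifteen-membered β-keto lactone with a vinyl group on C2, C8 triethylsilyl ether | C=C[C@@H]1/C=C(\C)C/C=C/[C@](C)(O[Si](CC)(CC)CC)CC/C=C(\C)C(=O)CC(=O)O1
A3 | alternative 2 | macrocyclic 10-phenylsulfonyl 8,13-diol lactol methyl acetal (C10 and acetal epimers) | C1[C@@](C)(O)/C=C/C/C(C)=C/[C@@H]2OC(OC)C[C@@H]2C[C@H](O)/C(C)=C/C1S(=O)(=O)c1ccccc1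
A4 | alternative 2 | seco C8–C9 epoxide with the C10 allylic phenyl sulfone and C13 hydroxyl (lactol methyl acetal) | C[C@@]1(CO1)/C=C/C/C(C)=C/[C@@H]2OC(OC)C[C@@H]2C[C@H](O)/C(C)=C/CS(=O)(=O)c1ccccc1
A5 | alternative 3 | fourteen-membered 11-en-13-one with C2 4-methoxybenzyl ether, C8 trimethylsilyl ether and 3-(tert-butyldimethylsilyloxy)prop-1-en-2-yl on C1 | COc1ccc(CO[C@H]2/C=C(\C)C/C=C/[C@](C)(O[Si](C)(C)C)CC/C=C(\C)C(=O)C[C@H]2C(=C)CO[Si](C)(C)C(C)(C)C)cc1
A6 | alternative 3 | sixteen-membered 2-methylene oxacycle (allyl vinyl ether C14=C13–O–C17–C15=C1), C15=C1 drawn with C17 and C2 trans in the ring | C=C1OC/C(CO[Si](C)(C)C(C)(C)C)=C/[C@@H](OCc2ccc(OC)cc2)/C=C(\C)C/C=C/[C@](C)(O[Si](C)(C)C)CC/C=C1\C
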